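A small charge of Kat, 0.2 mol% on Sub, works on a racemate in this flask, with Rea charged at 2.50 equiv, and you come at 1.0 h.

| setting | birch | maple | flask |
|---|---|---|---|
| Sub | 0.17 M | 0.66 M | 0.33 M |
| Sub2 | 0.17 M | 0.66 M | 0.33 M |
| Rea | 2.5 equiv | 2.5 equiv | 2.50 equiv |
| Kat | 0.2 mol% | 0.2 mol% | 0.2 mol% |
| remark | run made earlier | run made earlier |  |
| time |  |  | 1.0 h |

- birch (time / min: Sub / %, Sub2 / %): 5.00: 48.0, 49.8; 15.0: 47.2, 48.4; 30.0: 45.1, 46.1; 40.0: 44.2, 45.0; 60.0: 42.7, 43.0
- maple (time / min: Sub / %, Sub2 / %): 12.0: 30.3, 34.6; 25.0: 23.3, 25.5; 40.0: 17.9, 19.1; 50.0: 15.3, 16.8; 60.0: 13.3, 14.6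

(scatter of a reading: 0.3 percentage points)

- part of the Sub and Sub2 charged together that has reacted at 1.0 h
- excess of Pdt over Pdt2 in the product at 1.0 h
- excess of Sub2 over Sub among what is left of the two at 1.0 h

- Kat is single-handed; Sub and Sub2 are mirror images of each other, charged as a racemate, each of them at the stated concentration
- the numbers in the tables scatter by 0.3 percentage points (one standard deviation)
- an excess is the difference of the two amounts in percent of their sum
- an excess is below zero if the other one leads

The racemate gives me the zero of the scale: with equal charges and no interconversion, Pdt minus Pdt2 equals the gap, Sub2 minus Sub. But in birch that gap falls from 1.8 percentage points at 5.00 min to 0.3 points at 60.0 min, while the loss grows from 2.2 points to 14 points. So I take it that Sub and Sub2 interconvert (racemisation) and that a late gap understates the lead of Pdt. I read the selectivity early instead: the first-reading excess E, the gap over the summed loss at the first birch reading, is 81.8%, a rough reading, since each table value scatters by 0.3 points. Don't judge the product by the excess left in the flask: I expect Pdt to lead at about E. I assume that both handed rates carry Kat alike, so I carry E over to another loading. The forecast gives c 39%, eP 3.1% and eS 2%, noting “Sub is lost faster early on”; on eP I differ.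

The flask gives c 38.0%, eP 95.9% and eS 1.48%.

    Rea + Kat → Zet (k = 7.76 × 10⁻⁴ M⁻¹ s⁻¹)
    Sub ⇌ Sub2 (k = 0.00336 s⁻¹)
    Rea → Sdp (k = 9.08 × 10⁻⁶ s⁻¹)
    Rea + Kat + Sub2 → Kat + Pdt2 (k = 0.153 M⁻² s⁻¹)
    Rea ⇌ Imd (K = 11.0, k = 0.0760 s⁻¹)
    Rea + Kat + Sub → Kat + Pdt (k = 7.53 M⁻² s⁻¹)

The neighbouring flask, with 0.34 mol% of Kat, gets the same reckoning: I expect an excess of Pdt near E, 81.8%, not one scaled from what is left. It reaches c 51.8% with eS 2.15%, which the zero-interconversion balance would turn into a product excess of 2.00%, but its eP is 95.8%.

The runs stem from a simulated flask with made-up constants; noise was put on by code.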